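**Retrosynthetic overview**
1. Ring numbering: C1(=O), C2(OH), C3(CH3), C4(=O), C5(OH), C6(pentadecenyl). The quinone ring is the bis-enol of a cyclohexane-1,2,4,5-tetraone: C1/C2 and C4/C5 are two vicinal dicarbonyl pairs, and C3 and C6 are the two alkyl-bearing carbons between them. Every C(alkyl)–C(O) ring bond is therefore a Claisen retron, and the target is already at the oxidation level of a double-Claisen product.
2. Key disconnections: C2–C3 and C6–C1. C1–C2 come from dimethyl oxalate; C3–C6 come from (15Z)-icos-15-ene-3,4-dione, used as its chain-side silyl enol ether 8. The ethyl carbon (C3) is acylated first, and the chain carbon (C6) then closes the ring onto C1 in a Dieckmann step.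
3. The quinone ring is the only ring and is formed last. 8 comes from α-keto Weinreb amide 5 (enol silylation, then EtMgBr); 5 from the Grignard reagent of bromide 2 and bis-Weinreb oxamide 3; 2 from (Z)-hexadec-11-en-1-ol 1, which supplies the (Z)-alkene, the only stereochemical element.

Key step: step 5

Assumption: compounds 1, 3, 7 and 9 are taken as purchased; intermediates 10 and 11 exist in the flask as enolates and are drawn in their neutral keto forms, so C3 of each carries no defined configuration.

**Route**

Step 1
Reactants: 1 (Z)-hexadec-11-en-1-ol
Product: 2 (Z)-1-bromohexadec-11-ene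
Conditions: CBr4, PPh3, CH2Cl2, 0 °C to rt
Reagents that add atoms: carbon tetrabromide, BrC(Br)(Br)Br
Why: An Appel reaction converts the primary alcohol into the bromide under neutral conditions that leave the remote (Z)-alkene untouched.

Step 2
Reactants: 2 (Z)-1-bromohexadec-11-ene; 3 N,N'-dimethoxy-N,N'-dimethyloxamide
Product: 5 (13Z)-N-methoxy-N-methyl-2-oxooctadec-13-enamide, via Grignard reagent 4 (not isolated)
Conditions: Mg, THF, 40 °C; then added to 3 (1.5 equiv), THF, −78 to 0 °C; 1 M HCl
Reagents that add atoms: N,N'-dimethoxy-N,N'-dimethyloxamide (3), CON(C)C(=O)C(=O)N(C)OC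
Why: Grignard formation followed by a Weinreb-type monoacylation should stop at the α-keto amide, because N-methoxy-N-methylamide chelation holds the addition at the ketone oxidation level until the acidic quench, and inverse addition to excess 3 at low temperature limits attack on the second amide group.

Step 3
Reactants: 5 (13Z)-N-methoxy-N-methyl-2-oxooctadec-13-enamide
Product: 6 (2Z,13Z)-2-[(tert-butyldimethylsilyl)oxy]-N-methoxy-N-methyloctadeca-2,13-dienamide
Conditions: TBSOTf, Et3N, CH2Cl2, 0 °C to rt
Reagents that add atoms: tert-butyldimethylsilyl trifluoromethanesulfonate, CC(C)(C)[Si](C)(C)OS(=O)(=O)C(F)(F)F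
Why: Soft enolization and O-silylation can only take place toward C3, the sole α-CH2 of the α-keto amide, so the chain-side carbonyl is masked regiospecifically as its silyl enol ether, expected mainly as the (2Z)-isomer, a geometry of no consequence because this double bond is erased in step 5.

Step 4
Reactants: 6 (2Z,13Z)-2-[(tert-butyldimethylsilyl)oxy]-N-methoxy-N-methyloctadeca-2,13-dienamide; 7 ethylmagnesium bromide
Product: 8 (4Z,15Z)-4-[(tert-butyldimethylsilyl)oxy]icosa-4,15-dien-3-one
Conditions: EtMgBr, THF, −40 to 0 °C; sat. aq NH4Cl
Reagents that add atoms: ethylmagnesium bromide (7), CC[Mg]Br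
Why: In a Weinreb ketone synthesis the Grignard reagent should add once to the N-methoxy-N-methylamide, while the electron-rich, β-substituted silyloxy alkene disfavours conjugate addition and keeps the former ketone masked.

Step 5
Reactants: 8 (4Z,15Z)-4-[(tert-butyldimethylsilyl)oxy]icosa-4,15-dien-3-one; 9 dimethyl oxalate
Product: 12 2,5-dihydroxy-3-methyl-6-[(10Z)-pentadec-10-en-1-yl]cyclohexa-2,5-diene-1,4-dione, via silyl-masked dioxo ester 10 (not isolated), via acyclic trioxo ester 11 (not isolated)
Conditions: LiN(SiMe3)2 (1.05 equiv), THF, −78 °C; 9 (1.2 equiv), −78 to 0 °C; then NaOMe (4 equiv), MeOH, 0 to 50 °C; 1 M HCl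
Reagents that add atoms: dimethyl oxalate (9), COC(=O)C(=O)OC
Why: LiN(SiMe3)2 removes a proton from the ethyl CH2 of 8 (the only α-CH, since the chain-side carbonyl is locked as its silyl enol ether) and the lithium enolate undergoes a crossed Claisen condensation with dimethyl oxalate to give 10 as its enolate (ring bond C2–C3); methoxide then cleaves the Si–O bond and releases the regiodefined chain-side enolate (dianion of 11), whose carbon C6 attacks the terminal ester carbon C1 in a Dieckmann condensation, after which loss of methoxide and enolization give the dianion of 12. The closest known reaction types are the oxalate Claisen condensation of ketone enolates and the base-mediated Claisen/Dieckmann condensation of α-keto esters that leads to 3,6-dialkyl-2,5-dihydroxy-1,4-benzoquinones. The six-membered ring closes in the 6-(enolexo)-exo-trig mode, C6 (enolate carbon) onto C1 (ester carbonyl). No stereocentre is created: C3 of 10 and 11 is enolized and ends sp2, and the (Z)-alkene, bought with 1, lies far from every acidic site. The step needs the order of the two acylations (ethyl side first, chain carbon last), which the silyl enol ether secures, with the lithium dienolate kept at −78 °C so that the silyl group does not migrate to the neighbouring oxygen; it also needs C- rather than O-acylation in the closure, which the equilibrating NaOMe/MeOH medium should secure because any enol lactone is reopened by methoxide and the doubly deprotonated dihydroxyquinone is the thermodynamic sink. The oxidation level is already that of the quinone, so no oxidant is needed and acidification should liberate 12.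

**Compound list**
1 | (Z)-hexadec-11-en-1-ol | CCCC/C=C\CCCCCCCCCCO | starting material
2 | (Z)-1-bromohexadec-11-ene | CCCC/C=C\CCCCCCCCCCBr | intermediate
3 | N,N'-dimethoxy-N,N'-dimethyloxamide | CON(C)C(=O)C(=O)N(C)OC | starting material
4 | (Z)-hexadec-11-en-1-ylmagnesium bromide (Grignard reagent, not isolated) | CCCC/C=C\CCCCCCCCCC[Mg]Br | intermediate
5 | (13Z)-N-methoxy-N-methyl-2-oxooctadec-13-enamide | CCCC/C=C\CCCCCCCCCCC(=O)C(=O)N(C)OC | intermediate
6 | (2Z,13Z)-2-[(tert-butyldimethylsilyl)oxy]-N-methoxy-N-methyloctadeca-2,13-dienamide | CCCC/C=C\CCCCCCCCC/C=C(\O[Si](C)(C)C(C)(C)C)C(=O)N(C)OC | intermediate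
7 | ethylmagnesium bromide | CC[Mg]Br | starting material
8 | (4Z,15Z)-4-[(tert-butyldimethylsilyl)oxy]icosa-4,15-dien-3-one | CCCC/C=C\CCCCCCCCC/C=C(\O[Si](C)(C)C(C)(C)C)C(=O)CC | intermediate
9 | dimethyl oxalate | COC(=O)C(=O)OC | starting material
10 | methyl (5Z,16Z)-5-[(tert-butyldimethylsilyl)oxy]-3-methyl-2,4-dioxohenicosa-5,16-dienoate (silyl-masked dioxo ester, not isolated, present as its enolate) | CCCC/C=C\CCCCCCCCC/C=C(\O[Si](C)(C)C(C)(C)C)C(=O)C(C)C(=O)C(=O)OC | intermediate
11 | methyl (16Z)-3-methyl-2,4,5-trioxohenicos-16-enoate (acyclic trioxo ester, not isolated, present as its dianion) | CCCC/C=C\CCCCCCCCCCC(=O)C(=O)C(C)C(=O)C(=O)OC | intermediate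
12 | 2,5-dihydroxy-3-methyl-6-[(10Z)-pentadec-10-en-1-yl]cyclohexa-2,5-diene-1,4-dione | CCCC/C=C\CCCCCCCCCC1=C(O)C(=O)C(C)=C(O)C1=O | target

**Step count**
Total steps: 5. Longest linear sequence: 5 steps (1 to 12).

**Steps most likely to fail**

Step 5. What may go wrong: transfer or loss of the silyl group before the first Claisen condensation, so that both carbonyl groups enolize and self-condensation of the diketone competes; or ring closure through oxygen that is not corrected under the conditions. Fallback, a ring assembly from two α-keto esters (3 + 3 carbons) instead of masked diketone plus oxalate (4 + 2 carbons): it sets out from 2. Grignard reagent 4 is added to excess dimethyl oxalate 9 (THF, −78 °C), which should give methyl (13Z)-2-oxooctadec-13-enoate F1. F1 is then condensed with an excess of purchased methyl 2-oxobutanoate under NaOMe (MeOH/THF, rt to reflux), a mixed double Claisen condensation of the classical α-keto ester type in which the chain carbon again closes the ring onto an ester carbon. After acidification the symmetrical dimethyl co-product is removed by its low solubility in hydrocarbons, and the fallback comes back to the route at 12.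

Step 4. What may go wrong: conjugate addition of the Grignard reagent to the acrylamide, or attack at silicon with loss of the enol ether, instead of clean addition to the amide carbonyl. Fallback, a reduction, addition and oxidation sequence: it sets out from 6. Reduction with i-Bu2AlH (THF, −78 °C) should give (2Z,13Z)-2-[(tert-butyldimethylsilyl)oxy]octadeca-2,13-dienal F2. 1,2-Addition of EtMgBr 7 at −78 °C with a cold quench should give racemic (4Z,15Z)-4-[(tert-butyldimethylsilyl)oxy]icosa-4,15-dien-3-ol F3, whose stereocentre is removed at once by Dess–Martin oxidation (CH2Cl2, NaHCO3, rt). The fallback comes back to the route at 8.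

Step 3. What may go wrong: incomplete O-silylation, or hydrolytic cleavage of the silyl enol ether during work-up and chromatography. Fallback, giving up the mask: it sets out from 2. Grignard reagent 4 and then EtMgBr 7 are added in one pot to oxamide 3 (sequential double Weinreb addition, THF, −78 °C to rt, acidic quench), which should give (15Z)-icos-15-ene-3,4-dione F4. F4 is then treated with dimethyl oxalate 9 and NaOMe in MeOH at reflux, a fully equilibrating double Claisen condensation in which the order of the two acylations is no longer controlled but both orders converge on the same dianion. Acidification brings the fallback back to the route at 12.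

**Further compounds**
F1 | step 5 | methyl (13Z)-2-oxooctadec-13-enoate | CCCC/C=C\CCCCCCCCCCC(=O)C(=O)OC
F2 | step 4 | (2Z,13Z)-2-[(tert-butyldimethylsilyl)oxy]octadeca-2,13-dienal | CCCC/C=C\CCCCCCCCC/C=C(\O[Si](C)(C)C(C)(C)C)C=O
F3 | step 4 | (4Z,15Z)-4-[(tert-butyldimethylsilyl)oxy]icosa-4,15-dien-3-ol (racemic) | CCCC/C=C\CCCCCCCCC/C=C(\O[Si](C)(C)C(C)(C)C)C(O)CC
F4 | step 3 | (15Z)-icos-15-ene-3,4-dione | CCCC/C=C\CCCCCCCCCCC(=O)C(=O)CC
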